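The G left over at the last reading was 21 % of the charge in the noon run and 46 % in the winter run, so 0.498 M and 0.535 M of G had reacted, against 0.54 M of Q charged in each.

| setting | noon | winter | dawn | flask |
|---|---|---|---|---|
| G | 0.63 M | 0.99 M | 0.45 M | 0.45 M |
| Q | 0.54 M | 0.54 M | 1.1 M | 0.540 M |
| D | 0.45 M | 0.45 M | 0.45 M | 0.450 M |
| remark | run made earlier | run made earlier | run made earlier |  |
| time |  |  |  | 80 min |

- noon (time / min: G / %, L / %): 8.00: 22, 74; 15.0: 20, 71; 25.0: 20, 74; 30.0: 25, 77; 40.0: 20, 76; 50.0: 21, 74
- winter (time / min: G / %, L / %): 4.00: 48, 51; 6.00: 47, 51; 10.0: 50, 52; 20.0: 50, 50; 30.0: 47, 48; 50.0: 46, 51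
- dawn (time / min: G / %, L / %): 4.00: 5, 66; 12.0: 0, 35; 20.0: 0, 25; 30.0: 0, 13; 50.0: 0, 8

(each reading ± 2 percentage points)

- the earlier runs do not show how much of Q is bound; that part of a forecast is a guess

- part of the G that has reacted at 80 min
- share of the unused Q that is free and not bound as J, at 80 min

I built the new flask up one process at a time. With the main step by itself, G + Q → L at one Q per G, Q is the limiting reagent in the noon and winter runs, but the flask holds 0.540 M of Q against 0.45 M of G. That leaves 0.0900 M of spare Q, the Q charged beyond one per G, which is 20.0 % of the G.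

Then I added the second process. In the dawn run, with 1.1 M of Q, L fell from 35 % to 13 % between 12.0 min and 30.0 min, and I took it that L takes up Q too. These readings give L a half-life near 12.6 min in the dawn run, whose spare Q was 0.650 M. In the flask the spare Q would meet about 0.360 M of L, so by the same constant the half-life of that Q comes roughly to 22.7 min, shorter than the 80 min of the flask. I therefore expected the spare Q to be spent on L by then, leaving L near 80.0 % if G were used up.

The last noon readings of G and L fall 5 percentage points short of the charge, which, within the scatter, I read as this second step running while G remains, and I put c somewhat under 100 %. How much Q is bound, the runs do not show.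

The forecast gave 96 % (91 % to 99.5 %) and, for free Q, 30 % (5 % to 75 %), reading that dawn “hints at moderate binding to D”.

The flask gave 98.2 % and 88.1 %.

    Q + L → E + X (k = 0.230 L mol⁻¹ min⁻¹)
    D + X → Z (k = 56.0 L mol⁻¹ min⁻¹)
    Q + X ⇌ J, settled at all times (K = 1.50 L mol⁻¹)
    G + Q → L + X (k = 2.80 L mol⁻¹ min⁻¹)

The free share stood 58 points above the forecast; at 80.0 min D was at 0 % and X stood at 0.0899 M, and the pairing of Q with that X to J gives 88.1 % free. The spare Q plus the G left comes to 21.8 % of the G charged, and E stood at 21.8 %. In the neighbour flask with 0.92 M of Q, the spare is 104 % of the G, and E reached 87.5 % with L at 12.5 %. In the flask itself, the unbound Q left at 80.0 min, 0.0082 % of its charge, equals 0.00984 % of the G charged. At 800 min, G stood at 1.81 %, L at 76.4 %, E at 21.8 %, Q at 0 %, and c at 98.2 %.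

(The runs come from a simulation with constants of no real substance; the scatter is artificial.)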